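The route rests on reading the C17 ketone, the methyl-bearing C18 and the oxygenated C19 as an anti-aldol unit that is stored in a trans-β-lactone (oxetan-2-one ring O–C17–C18–C19). Carbon monoxide becomes C17: a Lewis acid/cobaltate catalyst inserts it into the C18–O bond of a cis-C18–C19 epoxide, forming the C17–C18 bond, closing the four-membered ring and inverting C18 in one operation. The precursor is the silyl-protected C18–C21 epoxy alcohol, its epoxide face relayed from the purchased C20 centre. Opening of the lactone, an Evans aldol, two Negishi couplings and a crotylation/metathesis-derived C1–C11 lactone complete the target.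

Key step: step 7

Remark: locants C1–C24 are those of the target (C1 lactone carbonyl, C24 carboxyl carbon, C16′ hydroxymethyl carbon), which is (4S,5R,10S,16S,18R,19R,20R; 6E,8Z,12E,14E,22E). CIP descriptors quoted for an intermediate are those of that intermediate. TBS = tert-butyldimethylsilyl, TES = triethylsilyl, TBDPS = tert-butyldiphenylsilyl. Compounds 34, 40 and 44 are taken as purchased.

Step 1
Reactants: 1 methyl (2R)-3-hydroxy-2-methylpropanoate
Product: 2 methyl (2R)-3-[(tert-butyldimethylsilyl)oxy]-2-methylpropanoate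
Conditions: tBuMe2SiCl, imidazole, CH2Cl2, 0 °C → rt
Reagents that add atoms: tert-butyldimethylsilyl chloride, C[Si](C)(Cl)C(C)(C)C
Why: Imidazole-promoted O-silylation of a primary alcohol is routine and leaves the future C20 centre untouched.

Step 2
Reactants: 2 methyl (2R)-3-[(tert-butyldimethylsilyl)oxy]-2-methylpropanoate
Product: 3 (2R)-3-[(tert-butyldimethylsilyl)oxy]-2-methylpropanal
Conditions: iBu2AlH (1.05 equiv), CH2Cl2, −78 °C; MeOH, aq. potassium sodium tartrate
Reagents that add atoms: none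
Why: Partial ester reduction stops at the aldehyde because the tetrahedral aluminium hemiacetal is stable at −78 °C, and a cold work-up avoids epimerisation of the α-centre.

Step 3
Reactants: 3 (2R)-3-[(tert-butyldimethylsilyl)oxy]-2-methylpropanal; 4 ethyltriphenylphosphonium bromide
Product: 6 tert-butyldimethyl{[(2S,3Z)-2-methylpent-3-en-1-yl]oxy}silane, via ethylidene ylide 5 (not isolated)
Conditions: KN(SiMe3)2, THF, 0 °C; then 3, −78 °C → rt
Reagents that add atoms: none
Why: The salt-free, non-stabilised ylide reacts under kinetic control (Wittig reaction) to give the (Z)-C18=C19 alkene without epimerising C20.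

Step 4
Reactants: 6 tert-butyldimethyl{[(2S,3Z)-2-methylpent-3-en-1-yl]oxy}silane
Product: 7 (2S,3Z)-2-methylpent-3-en-1-ol
Conditions: HF·pyridine, THF, 0 °C → rt; solvent removed by careful distillation (volatile product)
Reagents that add atoms: none
Why: Fluoride-driven desilylation frees the homoallylic hydroxyl that must direct the epoxidation.

Step 5
Reactants: 7 (2S,3Z)-2-methylpent-3-en-1-ol
Product: 8 (2R)-2-[(2R,3S)-3-methyloxiran-2-yl]propan-1-ol
Conditions: VO(acac)2 (3 mol%), tBuOOH (decane solution), CH2Cl2, 0 °C → rt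
Reagents that add atoms: tert-butyl hydroperoxide, CC(C)(C)OO
Why: In this hydroxyl-directed vanadium-catalysed epoxidation the vanadate ester delivers oxygen within a chair-like transition state in which allylic 1,3-strain with the cis-methyl group holds the C20–H in the alkene plane, so that oxygen adds anti to the C20 methyl and the cis-epoxide centres C18 and C19 are set from C20.

Step 6
Reactants: 8 (2R)-2-[(2R,3S)-3-methyloxiran-2-yl]propan-1-ol
Product: 9 tert-butyldimethyl{(2R)-2-[(2R,3S)-3-methyloxiran-2-yl]propoxy}silane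
Conditions: tBuMe2SiCl, imidazole, CH2Cl2, 0 °C
Reagents that add atoms: tert-butyldimethylsilyl chloride, C[Si](C)(Cl)C(C)(C)C
Why: Silylation gives a carbonylation substrate whose O21 can neither translactonise the coming β-lactone nor chelate the aluminium centre, and whose bulk adds to the steric shielding of C19.

Step 7
Reactants: 9 tert-butyldimethyl{(2R)-2-[(2R,3S)-3-methyloxiran-2-yl]propoxy}silane (cis-epoxide); 10 carbon monoxide
Product: 11 (3R,4R)-4-{(2R)-1-[(tert-butyldimethylsilyl)oxy]propan-2-yl}-3-methyloxetan-2-one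
Conditions: [(salph)Al(THF)2][Co(CO)4] (5 mol%; salph = N,N′-bis(3,5-di-tert-butylsalicylidene)-1,2-phenylenediaminate), CO (60 bar), THF, 50 °C
Reagents that add atoms: none
Why: The aluminium cation binds the epoxide oxygen, [Co(CO)4]− opens the ring by backside attack at the methyl-bearing C18, CO migrates into the new C18–Co bond to create C17–C18, and the aluminium alkoxide on C19 closes onto the acylcobalt carbon and releases the catalyst. The closest known reaction type is the Lewis acid/tetracarbonylcobaltate ring-expansion carbonylation of cis-2,3-disubstituted epoxides to trans-β-lactones. The oxetan-2-one ring closes in the 4-exo-trig mode by attack of O19 on the C17 acyl carbon. C18 is fixed by SN2 inversion while C19 and C20 are untouched, so the cis-epoxide should give the trans (anti-aldol) lactone. The step needs attack at C18 and not at C19, which is secured by the contrast between a methyl group and the α-branched C20 substituent, reinforced by the bulky, weakly Lewis-basic silyl ether on O21.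

Step 8
Reactants: 11 (3R,4R)-4-{(2R)-1-[(tert-butyldimethylsilyl)oxy]propan-2-yl}-3-methyloxetan-2-one
Product: 12 (2R,3R,4R)-5-[(tert-butyldimethylsilyl)oxy]-3-hydroxy-N-methoxy-N,2,4-trimethylpentanamide
Conditions: Me(MeO)NH·HCl, Me2AlCl, CH2Cl2, −30 °C → rt
Reagents that add atoms: N,O-dimethylhydroxylamine hydrochloride, CNOC.Cl
Why: The aluminium amide attacks the strained acyl carbon (acyl–oxygen cleavage, Weinreb amidation of a β-lactone), which frees the C19 hydroxyl and leaves C18 unchanged.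

Step 9
Reactants: 12 (2R,3R,4R)-5-[(tert-butyldimethylsilyl)oxy]-3-hydroxy-N-methoxy-N,2,4-trimethylpentanamide
Product: 13 (2R,3R,4R)-3,5-bis[(tert-butyldimethylsilyl)oxy]-N-methoxy-N,2,4-trimethylpentanamide
Conditions: tBuMe2SiOTf, 2,6-lutidine, CH2Cl2, −78 → 0 °C
Reagents that add atoms: tert-butyldimethylsilyl trifluoromethanesulfonate, C[Si](C)(OS(=O)(=O)C(F)(F)F)C(C)(C)C
Why: The silyl triflate/2,6-lutidine pair silylates the hindered secondary C19 hydroxyl under non-epimerising conditions.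

Step 10
Reactants: 13 (2R,3R,4R)-3,5-bis[(tert-butyldimethylsilyl)oxy]-N-methoxy-N,2,4-trimethylpentanamide
Product: 14 (2R,3R,4R)-3-[(tert-butyldimethylsilyl)oxy]-5-hydroxy-N-methoxy-N,2,4-trimethylpentanamide
Conditions: HF·pyridine, pyridine, THF, 0 °C; crude 14 used at once in step 11
Reagents that add atoms: none
Why: Buffered HF·pyridine cleaves the primary silyl ether far faster than the hindered secondary one, and immediate use of the δ-hydroxy amide forestalls its lactonisation.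

Step 11
Reactants: 14 (2R,3R,4R)-3-[(tert-butyldimethylsilyl)oxy]-5-hydroxy-N-methoxy-N,2,4-trimethylpentanamide
Product: 15 (2R,3S,4S)-3-[(tert-butyldimethylsilyl)oxy]-5-iodo-N-methoxy-N,2,4-trimethylpentanamide
Conditions: I2, PPh3, imidazole, CH2Cl2, 0 °C
Reagents that add atoms: iodine, II
Why: Appel-type iodination converts the primary alcohol into the C21 iodide by SN2 displacement of the oxyphosphonium group.

Step 12
Reactants: 16 ethyl 3-oxobutanoate
Product: 17 ethyl (2E)-3-{[(trifluoromethyl)sulfonyl]oxy}but-2-enoate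
Conditions: (CF3SO2)2O, aq. Me4NOH, hexanes, 5 °C
Reagents that add atoms: trifluoromethanesulfonic anhydride, O=S(=O)(OS(=O)(=O)C(F)(F)F)C(F)(F)F
Why: O-triflation of the non-chelated tetramethylammonium enolate, which prefers the extended form, should give the (E)-enol triflate.

Step 13
Reactants: 15 (2R,3S,4S)-3-[(tert-butyldimethylsilyl)oxy]-5-iodo-N-methoxy-N,2,4-trimethylpentanamide; 17 ethyl (2E)-3-{[(trifluoromethyl)sulfonyl]oxy}but-2-enoate
Product: 19 ethyl (2E,5R,6R,7R)-6-[(tert-butyldimethylsilyl)oxy]-8-[methoxy(methyl)amino]-3,5,7-trimethyl-8-oxooct-2-enoate, via alkylzinc iodide 18 (not isolated)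
Conditions: Zn dust (activated with BrCH2CH2Br and Me3SiCl), THF, 40 °C; then 17, Pd(PPh3)4 (5 mol%), THF, rt → 45 °C
Reagents that add atoms: none
Why: Zinc inserts into the primary C21–I bond without touching the Weinreb amide, and palladium-catalysed Negishi coupling with the enol triflate proceeds with retention to give the (22E)-enoate.

Step 14
Reactants: 19 ethyl (2E,5R,6R,7R)-6-[(tert-butyldimethylsilyl)oxy]-8-[methoxy(methyl)amino]-3,5,7-trimethyl-8-oxooct-2-enoate
Product: 20 (2R,3R,4R,6E)-3-[(tert-butyldimethylsilyl)oxy]-8-hydroxy-2,4,6-trimethyloct-6-enal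
Conditions: iBu2AlH (4.5 equiv), CH2Cl2, −78 → −40 °C; MeOH, aq. potassium sodium tartrate
Reagents that add atoms: none
Why: Excess hydride reduces the Weinreb amide to the C17 aldehyde through its stable chelate and the enoate to the C24 allylic alcohol in one operation.

Step 15
Reactants: 20 (2R,3R,4R,6E)-3-[(tert-butyldimethylsilyl)oxy]-8-hydroxy-2,4,6-trimethyloct-6-enal
Product: 21 (2R,3R,4R,6E)-3-[(tert-butyldimethylsilyl)oxy]-2,4,6-trimethyl-8-[(triethylsilyl)oxy]oct-6-enal
Conditions: Et3SiCl, imidazole, CH2Cl2, 0 °C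
Reagents that add atoms: chlorotriethylsilane, CC[Si](Cl)(CC)CC
Why: Mild silylation caps the primary allylic hydroxyl and leaves the epimerisable aldehyde untouched.

Step 16
Reactants: 22 pent-3-yn-1-ol
Product: 24 (3E)-4-iodopent-3-en-1-ol, via alkenylzirconocene 23 (not isolated)
Conditions: Cp2Zr(H)Cl (2.3 equiv), THF, rt → 40 °C; then I2, 0 °C
Reagents that add atoms: iodine, II
Why: Syn hydrozirconation places zirconium on the less hindered, methyl-bearing alkyne carbon after equilibration, and iodinolysis with retention gives the (E)-vinyl iodide.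

Step 17
Reactants: 24 (3E)-4-iodopent-3-en-1-ol
Product: 25 (3E)-4-iodopent-3-enoic acid
Conditions: CrO3, aq. H2SO4, acetone, 0 °C
Reagents that add atoms: water, O
Why: Jones oxidation takes the primary alcohol through the aldehyde hydrate to the acid at 0 °C without moving the β,γ-double bond into conjugation.

Step 18
Reactants: 25 (3E)-4-iodopent-3-enoic acid; 26 (4R)-4-benzyl-1,3-oxazolidin-2-one
Product: 28 (4R)-4-benzyl-3-[(3E)-4-iodopent-3-enoyl]-1,3-oxazolidin-2-one, via mixed pivalic anhydride 27 (not isolated)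
Conditions: Me3CCOCl, Et3N, THF, −20 °C; then LiCl, 26, −20 °C → rt
Reagents that add atoms: none
Why: The mixed pivalic anhydride N-acylates the oxazolidinone under LiCl/Et3N activation without isomerising the β,γ-unsaturated acyl group.

Step 19
Reactants: 28 (4R)-4-benzyl-3-[(3E)-4-iodopent-3-enoyl]-1,3-oxazolidin-2-one; 21 (2R,3R,4R,6E)-3-[(tert-butyldimethylsilyl)oxy]-2,4,6-trimethyl-8-[(triethylsilyl)oxy]oct-6-enal
Product: 30 (4R)-4-benzyl-3-{(2R,3S,4S,5R,6R,8E)-5-[(tert-butyldimethylsilyl)oxy]-3-hydroxy-2-[(1E)-2-iodoprop-1-en-1-yl]-4,6,8-trimethyl-10-[(triethylsilyl)oxy]dec-8-enoyl}-1,3-oxazolidin-2-one (syn-aldol adduct), via boron enolate 29 (not isolated)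
Conditions: Bu2BOTf, Et3N, CH2Cl2, −78 → 0 °C; then 21, −78 → 0 °C; pH 7 buffer, MeOH, 30% H2O2, 0 °C
Reagents that add atoms: none
Why: In this Evans syn-aldol the (Z)-boron dienolate reacts at its α-carbon through a Zimmerman–Traxler transition state whose face is fixed by the (R)-benzyl auxiliary, which sets C16 (and the C17 carbinol that is oxidised later) while the C14=C15 geometry is carried through unchanged.

Step 20
Reactants: 30 syn-aldol adduct
Product: 31 (2S,3R,4S,5R,6R,8E)-5-[(tert-butyldimethylsilyl)oxy]-2-[(1E)-2-iodoprop-1-en-1-yl]-4,6,8-trimethyl-10-[(triethylsilyl)oxy]dec-8-ene-1,3-diol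
Conditions: LiBH4, MeOH (1 equiv), THF, 0 °C
Reagents that add atoms: none
Why: Borohydride cleaves the imide reductively, turning the exocyclic acyl carbon into the C16′ hydroxymethyl group and returning the oxazolidinone.

Step 21
Reactants: 31 (2S,3R,4S,5R,6R,8E)-5-[(tert-butyldimethylsilyl)oxy]-2-[(1E)-2-iodoprop-1-en-1-yl]-4,6,8-trimethyl-10-[(triethylsilyl)oxy]dec-8-ene-1,3-diol
Product: 33 fully silylated C14–C24 vinyl iodide (14-iodo; 16′-O-TBDPS; 17-O-TES; 19-O-TBS; 24-O-TES; 14E,22E; 16S,17R,18R,19R,20R), via mono-TBDPS ether 32 (not isolated)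
Conditions: tBuPh2SiCl, imidazole, CH2Cl2, 0 °C → rt; then Et3SiOTf, 2,6-lutidine, −78 → 0 °C
Reagents that add atoms: tert-butyl(chloro)diphenylsilane, CC(C)(C)[Si](Cl)(c1ccccc1)c1ccccc1; triethylsilyl trifluoromethanesulfonate, CC[Si](CC)(CC)OS(=O)(=O)C(F)(F)F
Why: The bulky chlorosilane silylates only the primary C16′ hydroxyl, after which the hindered C17 hydroxyl is capped in the same flask with a labile triethylsilyl group that can be removed before the final oxidation.

Step 22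
Reactants: 33 fully silylated C14–C24 vinyl iodide; 34 (E)-1,2-bis(tributylstannyl)ethene
Product: 35 C12–C24 dienylstannane, the 12-tributylstannyl homologue of 33 with the same silyl groups (12E,14E,22E; 16S,17R,18R,19R,20R)
Conditions: 34 (3 equiv), PdCl2(MeCN)2 (5 mol%), DMF, rt, dark
Reagents that add atoms: none
Why: Stille coupling proceeds with retention at both alkenes and, with the bis-stannane in excess, should stop after one coupling to give the (12E,14E)-dienylstannane.

Step 23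
Reactants: 35 C12–C24 dienylstannane
Product: 36 C12–C24 dienyl iodide, the 12-iodo analogue of 35 (12E,14E,22E; 16S,17R,18R,19R,20R)
Conditions: I2, CH2Cl2, 0 °C; aq. Na2S2O3
Reagents that add atoms: iodine, II
Why: Iododestannylation occurs by ipso substitution with retention and gives the (E,E)-dienyl iodide.

Step 24
Reactants: 37 methyl (2S)-3-hydroxy-2-methylpropanoate
Product: 38 methyl (2S)-3-[(tert-butyldimethylsilyl)oxy]-2-methylpropanoate
Conditions: tBuMe2SiCl, imidazole, CH2Cl2, 0 °C → rt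
Reagents that add atoms: tert-butyldimethylsilyl chloride, C[Si](C)(Cl)C(C)(C)C
Why: Routine silylation of the primary alcohol keeps the future C10 centre intact.

Step 25
Reactants: 38 methyl (2S)-3-[(tert-butyldimethylsilyl)oxy]-2-methylpropanoate
Product: 39 (2S)-3-[(tert-butyldimethylsilyl)oxy]-2-methylpropanal
Conditions: iBu2AlH (1.05 equiv), CH2Cl2, −78 °C; MeOH, aq. potassium sodium tartrate
Reagents that add atoms: none
Why: Low-temperature partial reduction stops at the aldehyde and a cold work-up preserves the α-centre.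

Step 26
Reactants: 39 (2S)-3-[(tert-butyldimethylsilyl)oxy]-2-methylpropanal; 40 ethyl 2-[bis(2,2,2-trifluoroethoxy)phosphoryl]propanoate
Product: 41 ethyl (2Z,4R)-5-[(tert-butyldimethylsilyl)oxy]-2,4-dimethylpent-2-enoate
Conditions: 40, KN(SiMe3)2, 18-crown-6, THF, −78 °C; then 39, −78 °C
Reagents that add atoms: none
Why: In this Still–Gennari olefination the electron-poor bis(trifluoroethyl) phosphonate makes the oxaphosphetane collapse faster than it can equilibrate, so the kinetic (Z)-enoate forms and fixes the C8=C9 geometry at −78 °C without epimerising C10.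

Step 27
Reactants: 41 ethyl (2Z,4R)-5-[(tert-butyldimethylsilyl)oxy]-2,4-dimethylpent-2-enoate
Product: 42 (2Z,4R)-5-[(tert-butyldimethylsilyl)oxy]-2,4-dimethylpent-2-en-1-ol
Conditions: iBu2AlH (2.3 equiv), CH2Cl2, −78 °C; MeOH, aq. potassium sodium tartrate
Reagents that add atoms: none
Why: 1,2-Reduction of the enoate by excess hydride gives the allylic alcohol without touching the alkene geometry or the silyl ether.

Step 28
Reactants: 42 (2Z,4R)-5-[(tert-butyldimethylsilyl)oxy]-2,4-dimethylpent-2-en-1-ol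
Product: 43 (2Z,4R)-5-[(tert-butyldimethylsilyl)oxy]-2,4-dimethylpent-2-enal
Conditions: MnO2 (activated, excess), CH2Cl2, rt; filtered and used at once in step 29
Reagents that add atoms: none
Why: Neutral heterogeneous oxidation of the allylic alcohol by MnO2 gives the (Z)-enal without the acid or base that would isomerise it to the (E)-enal.

Step 29
Reactants: 43 (2Z,4R)-5-[(tert-butyldimethylsilyl)oxy]-2,4-dimethylpent-2-enal; 44 (triphenylphosphoranylidene)acetaldehyde
Product: 45 (2E,4Z,6R)-7-[(tert-butyldimethylsilyl)oxy]-4,6-dimethylhepta-2,4-dienal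
Conditions: 44 (1.2 equiv), toluene, 60 °C
Reagents that add atoms: none
Why: The stabilised formyl ylide adds reversibly (Wittig reaction) and gives the (E)-C6=C7 alkene, the product dienal being less electrophilic than the starting enal so that a second homologation is slow.

Step 30
Reactants: 45 (2E,4Z,6R)-7-[(tert-butyldimethylsilyl)oxy]-4,6-dimethylhepta-2,4-dienal; 46 (E)-but-2-ene
Product: 49 (3S,4R,5E,7Z,9R)-10-[(tert-butyldimethylsilyl)oxy]-3,7,9-trimethyldeca-1,5,7-trien-4-ol, via crotylpotassium 47 (not isolated), via crotylborane 48 (not isolated)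
Conditions: 46, KOtBu, nBuLi, THF, −78 → −45 °C; (−)-Ipc2BOMe [from (+)-α-pinene], −78 °C; BF3·OEt2; then 45, −78 °C; NaOH, H2O2, 0 °C → rt
Reagents that add atoms: none
Why: In this Brown crotylboration the (E)-crotylborane adds through a chair transition state to give the anti product, and the isopinocampheyl groups direct attack to the Si face of the aldehyde, which sets C4 (S) and C5 (R).

Step 31
Reactants: 49 (3S,4R,5E,7Z,9R)-10-[(tert-butyldimethylsilyl)oxy]-3,7,9-trimethyldeca-1,5,7-trien-4-ol; 50 acryloyl chloride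
Product: 51 (3S,4R,5E,7Z,9R)-10-[(tert-butyldimethylsilyl)oxy]-3,7,9-trimethyldeca-1,5,7-trien-4-yl prop-2-enoate
Conditions: Et3N, CH2Cl2, −20 → 0 °C
Reagents that add atoms: none
Why: O-acylation of the secondary alcohol installs C1–C2 with retention at C5.

Step 32
Reactants: 51 (3S,4R,5E,7Z,9R)-10-[(tert-butyldimethylsilyl)oxy]-3,7,9-trimethyldeca-1,5,7-trien-4-yl prop-2-enoate
Product: 52 (5S,6R)-6-[(1E,3Z,5R)-6-[(tert-butyldimethylsilyl)oxy]-3,5-dimethylhexa-1,3-dien-1-yl]-5-methyl-5,6-dihydro-2H-pyran-2-one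
Conditions: second-generation Grubbs catalyst RuCl2(=CHPh)(PCy3)(H2IMes) (5 mol%), CH2Cl2 (3 mM), 40 °C
Reagents that add atoms: none
Why: Ring-closing metathesis starts at the terminal vinyl group and closes the six-membered lactone onto the acrylate with loss of ethene, the conjugated internal alkenes being too hindered to compete.

Step 33
Reactants: 52 (5S,6R)-6-[(1E,3Z,5R)-6-[(tert-butyldimethylsilyl)oxy]-3,5-dimethylhexa-1,3-dien-1-yl]-5-methyl-5,6-dihydro-2H-pyran-2-one
Product: 53 (5S,6R)-6-[(1E,3Z,5R)-6-hydroxy-3,5-dimethylhexa-1,3-dien-1-yl]-5-methyl-5,6-dihydro-2H-pyran-2-one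
Conditions: HF·pyridine, pyridine, THF, 0 °C → rt
Reagents that add atoms: none
Why: Buffered HF·pyridine removes the primary silyl ether under mildly acidic conditions that the unsaturated lactone and the diene tolerate.

Step 34
Reactants: 53 (5S,6R)-6-[(1E,3Z,5R)-6-hydroxy-3,5-dimethylhexa-1,3-dien-1-yl]-5-methyl-5,6-dihydro-2H-pyran-2-one
Product: 54 (5S,6R)-6-[(1E,3Z,5R)-6-iodo-3,5-dimethylhexa-1,3-dien-1-yl]-5-methyl-5,6-dihydro-2H-pyran-2-one
Conditions: I2, PPh3, imidazole, CH2Cl2, 0 °C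
Reagents that add atoms: iodine, II
Why: Appel-type iodination converts the primary C11 alcohol into the iodide under neutral conditions.

Step 35
Reactants: 54 (5S,6R)-6-[(1E,3Z,5R)-6-iodo-3,5-dimethylhexa-1,3-dien-1-yl]-5-methyl-5,6-dihydro-2H-pyran-2-one (C1–C11 iodide); 36 C12–C24 dienyl iodide
Product: 56 fully protected C1–C24 lactone (16′-O-TBDPS; 17-O-TES; 19-O-TBS; 24-O-TES; 6E,8Z,12E,14E,22E; 4S,5R,10S,16S,17R,18R,19R,20R), via alkylzinc iodide 55 (not isolated)
Conditions: Zn dust (activated with BrCH2CH2Br and Me3SiCl), THF, 35 °C; then 36, Pd(PPh3)4 (5 mol%), THF, rt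
Reagents that add atoms: none
Why: Zinc inserts into the primary C–I bond without attacking the lactone, and the sp3–sp2 Negishi coupling forms C11–C12 with retention of the dienyl iodide geometry under neutral conditions.

Step 36
Reactants: 56 fully protected C1–C24 lactone
Product: 57 17,24-diol with the 16′-O-TBDPS and 19-O-TBS groups retained (4S,5R,10S,16S,17R,18S,19R,20R)
Conditions: pyridinium p-toluenesulfonate (cat.), MeOH/CH2Cl2, 0 °C
Reagents that add atoms: none
Why: Mild acidic methanolysis removes both triethylsilyl ethers and leaves the far more stable tert-butylsilyl ethers in place.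

Step 37
Reactants: 57 17,24-diol
Product: 58 17-ketone 24-aldehyde with the 16′-O-TBDPS and 19-O-TBS groups retained (4S,5R,10S,16S,18R,19R,20R)
Conditions: Dess–Martin periodinane, NaHCO3, CH2Cl2, 0 °C → rt
Reagents that add atoms: none
Why: The buffered periodinane oxidises the secondary C17 alcohol to the ketone and the allylic C24 alcohol to the enal without epimerising C16 or C18.

Step 38
Reactants: 58 17-ketone 24-aldehyde
Product: 59 C24 carboxylic acid with the 16′-O-TBDPS and 19-O-TBS groups retained (4S,5R,10S,16S,18R,19R,20R)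
Conditions: NaClO2, NaH2PO4, 2-methylbut-2-ene, tBuOH/H2O, 0 °C
Reagents that add atoms: sodium chlorite, [Na+].[O-]Cl=O
Why: Pinnick oxidation converts the enal selectively into the acid at about pH 4, the alkene scavenger protecting the polyene from hypochlorous acid.

Step 39
Reactants: 59 C24 carboxylic acid (bis-silyl ether)
Product: 60 target, (2E,5R,6R,7R,9S,10E,12E,15S,16Z,18E)-6-hydroxy-9-(hydroxymethyl)-3,5,7,11,15,17-hexamethyl-19-[(2R,3S)-3-methyl-6-oxo-3,6-dihydro-2H-pyran-2-yl]-8-oxononadeca-2,10,12,16,18-pentaenoic acid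
Conditions: HF·pyridine (excess), pyridine, THF, 0 °C → rt
Reagents that add atoms: none
Why: HF·pyridine removes the two remaining silyl ethers under mildly acidic conditions that should spare the β-hydroxy ketone, the C16 centre and the lactone.

Compound list
1 | methyl (2R)-3-hydroxy-2-methylpropanoate | COC(=O)[C@H](C)CO | starting material
2 | methyl (2R)-3-[(tert-butyldimethylsilyl)oxy]-2-methylpropanoate | COC(=O)[C@H](C)CO[Si](C)(C)C(C)(C)C | intermediate
3 | (2R)-3-[(tert-butyldimethylsilyl)oxy]-2-methylpropanal | O=C[C@H](C)CO[Si](C)(C)C(C)(C)C | intermediate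
4 | ethyltriphenylphosphonium bromide | CC[P+](c1ccccc1)(c1ccccc1)c1ccccc1.[Br-] | starting material
5 | ethylidene(triphenyl)phosphorane | CC=P(c1ccccc1)(c1ccccc1)c1ccccc1 | intermediate
6 | tert-butyldimethyl{[(2S,3Z)-2-methylpent-3-en-1-yl]oxy}silane | C/C=C\[C@H](C)CO[Si](C)(C)C(C)(C)C | intermediate
7 | (2S,3Z)-2-methylpent-3-en-1-ol | C/C=C\[C@H](C)CO | intermediate
8 | (2R)-2-[(2R,3S)-3-methyloxiran-2-yl]propan-1-ol | C[C@@H]1O[C@@H]1[C@H](C)CO | intermediate
9 | tert-butyldimethyl{(2R)-2-[(2R,3S)-3-methyloxiran-2-yl]propoxy}silane | C[C@@H]1O[C@@H]1[C@H](C)CO[Si](C)(C)C(C)(C)C | intermediate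
10 | carbon monoxide | [C-]#[O+] | starting material
11 | (3R,4R)-4-{(2R)-1-[(tert-butyldimethylsilyl)oxy]propan-2-yl}-3-methyloxetan-2-one | O=C1[C@H](C)[C@H](O1)[C@H](C)CO[Si](C)(C)C(C)(C)C | intermediate
12 | (2R,3R,4R)-5-[(tert-butyldimethylsilyl)oxy]-3-hydroxy-N-methoxy-N,2,4-trimethylpentanamide | CON(C)C(=O)[C@H](C)[C@H](O)[C@H](C)CO[Si](C)(C)C(C)(C)C | intermediate
13 | (2R,3R,4R)-3,5-bis[(tert-butyldimethylsilyl)oxy]-N-methoxy-N,2,4-trimethylpentanamide | CON(C)C(=O)[C@H](C)[C@H](O[Si](C)(C)C(C)(C)C)[C@H](C)CO[Si](C)(C)C(C)(C)C | intermediate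
14 | (2R,3R,4R)-3-[(tert-butyldimethylsilyl)oxy]-5-hydroxy-N-methoxy-N,2,4-trimethylpentanamide | CON(C)C(=O)[C@H](C)[C@H](O[Si](C)(C)C(C)(C)C)[C@H](C)CO | intermediate
15 | (2R,3S,4S)-3-[(tert-butyldimethylsilyl)oxy]-5-iodo-N-methoxy-N,2,4-trimethylpentanamide | CON(C)C(=O)[C@H](C)[C@H](O[Si](C)(C)C(C)(C)C)[C@H](C)CI | intermediate
16 | ethyl 3-oxobutanoate | CCOC(=O)CC(C)=O | starting material
17 | ethyl (2E)-3-{[(trifluoromethyl)sulfonyl]oxy}but-2-enoate | CCOC(=O)/C=C(\C)OS(=O)(=O)C(F)(F)F | intermediate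
18 | alkylzinc iodide of 15 (C21–ZnI) | CON(C)C(=O)[C@H](C)[C@H](O[Si](C)(C)C(C)(C)C)[C@H](C)C[Zn]I | intermediate
19 | ethyl (2E,5R,6R,7R)-6-[(tert-butyldimethylsilyl)oxy]-8-[methoxy(methyl)amino]-3,5,7-trimethyl-8-oxooct-2-enoate | CON(C)C(=O)[C@H](C)[C@H](O[Si](C)(C)C(C)(C)C)[C@H](C)C/C(C)=C/C(=O)OCC | intermediate
20 | (2R,3R,4R,6E)-3-[(tert-butyldimethylsilyl)oxy]-8-hydroxy-2,4,6-trimethyloct-6-enal | O=C[C@H](C)[C@H](O[Si](C)(C)C(C)(C)C)[C@H](C)C/C(C)=C/CO | intermediate
21 | (2R,3R,4R,6E)-3-[(tert-butyldimethylsilyl)oxy]-2,4,6-trimethyl-8-[(triethylsilyl)oxy]oct-6-enal | O=C[C@H](C)[C@H](O[Si](C)(C)C(C)(C)C)[C@H](C)C/C(C)=C/CO[Si](CC)(CC)CC | intermediate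
22 | pent-3-yn-1-ol | CC#CCCO | starting material
23 | (E)-alkenylzirconocene chloride of 22 (Zr on C4, O-zirconated) | C/C(=C\CCO[Zr](Cl)(C1C=CC=C1)C1C=CC=C1)[Zr](Cl)(C1C=CC=C1)C1C=CC=C1 | intermediate
24 | (3E)-4-iodopent-3-en-1-ol | C/C(I)=C\CCO | intermediate
25 | (3E)-4-iodopent-3-enoic acid | C/C(I)=C\CC(=O)O | intermediate
26 | (4R)-4-benzyl-1,3-oxazolidin-2-one | O=C1OC[C@@H](Cc2ccccc2)N1 | starting material
27 | (3E)-4-iodopent-3-enoic pivalic anhydride | C/C(I)=C\CC(=O)OC(=O)C(C)(C)C | intermediate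
28 | (4R)-4-benzyl-3-[(3E)-4-iodopent-3-enoyl]-1,3-oxazolidin-2-one | C/C(I)=C\CC(=O)N1[C@H](Cc2ccccc2)COC1=O | intermediate
29 | (Z)-dibutylboron dienolate of 28 | CCCCB(CCCC)O/C(=C\C=C(/C)I)N1[C@H](Cc2ccccc2)COC1=O | intermediate
30 | (4R)-4-benzyl-3-{(2R,3S,4S,5R,6R,8E)-5-[(tert-butyldimethylsilyl)oxy]-3-hydroxy-2-[(1E)-2-iodoprop-1-en-1-yl]-4,6,8-trimethyl-10-[(triethylsilyl)oxy]dec-8-enoyl}-1,3-oxazolidin-2-one | I/C(C)=C/[C@@H](C(=O)N1[C@H](Cc2ccccc2)COC1=O)[C@@H](O)[C@H](C)[C@H](O[Si](C)(C)C(C)(C)C)[C@H](C)C/C(C)=C/CO[Si](CC)(CC)CC | intermediate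
31 | (2S,3R,4S,5R,6R,8E)-5-[(tert-butyldimethylsilyl)oxy]-2-[(1E)-2-iodoprop-1-en-1-yl]-4,6,8-trimethyl-10-[(triethylsilyl)oxy]dec-8-ene-1,3-diol | I/C(C)=C/[C@@H](CO)[C@@H](O)[C@H](C)[C@H](O[Si](C)(C)C(C)(C)C)[C@H](C)C/C(C)=C/CO[Si](CC)(CC)CC | intermediate
32 | 16′-O-tert-butyldiphenylsilyl ether of 31 (17-OH free) | I/C(C)=C/[C@@H](CO[Si](c1ccccc1)(c1ccccc1)C(C)(C)C)[C@@H](O)[C@H](C)[C@H](O[Si](C)(C)C(C)(C)C)[C@H](C)C/C(C)=C/CO[Si](CC)(CC)CC | intermediate
33 | C14–C24 vinyl iodide: 14-iodo, 16′-O-tert-butyldiphenylsilyl, 17-O-triethylsilyl, 19-O-tert-butyldimethylsilyl, 24-O-triethylsilyl (14E,22E; 16S,17R,18R,19R,20R) | I/C(C)=C/[C@@H](CO[Si](c1ccccc1)(c1ccccc1)C(C)(C)C)[C@@H](O[Si](CC)(CC)CC)[C@H](C)[C@H](O[Si](C)(C)C(C)(C)C)[C@H](C)C/C(C)=C/CO[Si](CC)(CC)CC | intermediate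
34 | (E)-1,2-bis(tributylstannyl)ethene | CCCC[Sn](CCCC)(CCCC)/C=C/[Sn](CCCC)(CCCC)CCCC | starting material
35 | C12–C24 dienylstannane: 12-tributylstannyl, silyl groups as in 33 (12E,14E,22E; 16S,17R,18R,19R,20R) | CCCC[Sn](CCCC)(CCCC)/C=C/C(C)=C/[C@@H](CO[Si](c1ccccc1)(c1ccccc1)C(C)(C)C)[C@@H](O[Si](CC)(CC)CC)[C@H](C)[C@H](O[Si](C)(C)C(C)(C)C)[C@H](C)C/C(C)=C/CO[Si](CC)(CC)CC | intermediate
36 | C12–C24 dienyl iodide: 12-iodo, silyl groups as in 33 (12E,14E,22E; 16S,17R,18R,19R,20R) | I/C=C/C(C)=C/[C@@H](CO[Si](c1ccccc1)(c1ccccc1)C(C)(C)C)[C@@H](O[Si](CC)(CC)CC)[C@H](C)[C@H](O[Si](C)(C)C(C)(C)C)[C@H](C)C/C(C)=C/CO[Si](CC)(CC)CC | intermediate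
37 | methyl (2S)-3-hydroxy-2-methylpropanoate | COC(=O)[C@@H](C)CO | starting material
38 | methyl (2S)-3-[(tert-butyldimethylsilyl)oxy]-2-methylpropanoate | COC(=O)[C@@H](C)CO[Si](C)(C)C(C)(C)C | intermediate
39 | (2S)-3-[(tert-butyldimethylsilyl)oxy]-2-methylpropanal | O=C[C@@H](C)CO[Si](C)(C)C(C)(C)C | intermediate
40 | ethyl 2-[bis(2,2,2-trifluoroethoxy)phosphoryl]propanoate | CCOC(=O)C(C)P(=O)(OCC(F)(F)F)OCC(F)(F)F | starting material
41 | ethyl (2Z,4R)-5-[(tert-butyldimethylsilyl)oxy]-2,4-dimethylpent-2-enoate | CC(=C/[C@@H](C)CO[Si](C)(C)C(C)(C)C)/C(=O)OCC | intermediate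
42 | (2Z,4R)-5-[(tert-butyldimethylsilyl)oxy]-2,4-dimethylpent-2-en-1-ol | CC(=C/[C@@H](C)CO[Si](C)(C)C(C)(C)C)/CO | intermediate
43 | (2Z,4R)-5-[(tert-butyldimethylsilyl)oxy]-2,4-dimethylpent-2-enal | CC(=C/[C@@H](C)CO[Si](C)(C)C(C)(C)C)/C=O | intermediate
44 | (triphenylphosphoranylidene)acetaldehyde | O=CC=P(c1ccccc1)(c1ccccc1)c1ccccc1 | starting material
45 | (2E,4Z,6R)-7-[(tert-butyldimethylsilyl)oxy]-4,6-dimethylhepta-2,4-dienal | CC(=C/[C@@H](C)CO[Si](C)(C)C(C)(C)C)/C=C/C=O | intermediate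
46 | (E)-but-2-ene | C/C=C/C | starting material
47 | (E)-but-2-en-1-ylpotassium | C/C=C/C[K] | intermediate
48 | B-[(E)-but-2-en-1-yl]diisopinocampheylborane, isopinocampheyl groups from (+)-α-pinene | C/C=C/CB([C@@H]1C[C@@H]2C[C@H]([C@H]1C)C2(C)C)[C@@H]1C[C@@H]2C[C@H]([C@H]1C)C2(C)C | intermediate
49 | (3S,4R,5E,7Z,9R)-10-[(tert-butyldimethylsilyl)oxy]-3,7,9-trimethyldeca-1,5,7-trien-4-ol | CC(=C/[C@@H](C)CO[Si](C)(C)C(C)(C)C)/C=C/[C@@H](O)[C@@H](C)C=C | intermediate
50 | acryloyl chloride | C=CC(Cl)=O | starting material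
51 | (3S,4R,5E,7Z,9R)-10-[(tert-butyldimethylsilyl)oxy]-3,7,9-trimethyldeca-1,5,7-trien-4-yl prop-2-enoate | CC(=C/[C@@H](C)CO[Si](C)(C)C(C)(C)C)/C=C/[C@@H](OC(=O)C=C)[C@@H](C)C=C | intermediate
52 | (5S,6R)-6-[(1E,3Z,5R)-6-[(tert-butyldimethylsilyl)oxy]-3,5-dimethylhexa-1,3-dien-1-yl]-5-methyl-5,6-dihydro-2H-pyran-2-one | CC(=C/[C@@H](C)CO[Si](C)(C)C(C)(C)C)/C=C/[C@H]1OC(=O)C=C[C@@H]1C | intermediate
53 | (5S,6R)-6-[(1E,3Z,5R)-6-hydroxy-3,5-dimethylhexa-1,3-dien-1-yl]-5-methyl-5,6-dihydro-2H-pyran-2-one | CC(=C/[C@@H](C)CO)/C=C/[C@H]1OC(=O)C=C[C@@H]1C | intermediate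
54 | (5S,6R)-6-[(1E,3Z,5R)-6-iodo-3,5-dimethylhexa-1,3-dien-1-yl]-5-methyl-5,6-dihydro-2H-pyran-2-one | CC(=C/[C@@H](C)CI)/C=C/[C@H]1OC(=O)C=C[C@@H]1C | intermediate
55 | alkylzinc iodide of 54 (C11–ZnI) | CC(=C/[C@@H](C)C[Zn]I)/C=C/[C@H]1OC(=O)C=C[C@@H]1C | intermediate
56 | protected C1–C24 lactone: 16′-O-tert-butyldiphenylsilyl, 17-O-triethylsilyl, 19-O-tert-butyldimethylsilyl, 24-O-triethylsilyl (4S,5R,10S,16S,17R,18R,19R,20R) | CC(=C/[C@@H](C)C/C=C/C(C)=C/[C@@H](CO[Si](c1ccccc1)(c1ccccc1)C(C)(C)C)[C@@H](O[Si](CC)(CC)CC)[C@H](C)[C@H](O[Si](C)(C)C(C)(C)C)[C@H](C)C/C(C)=C/CO[Si](CC)(CC)CC)/C=C/[C@H]1OC(=O)C=C[C@@H]1C | intermediate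
57 | 17,24-diol: 16′-O-tert-butyldiphenylsilyl, 19-O-tert-butyldimethylsilyl (4S,5R,10S,16S,17R,18S,19R,20R) | CC(=C/[C@@H](C)C/C=C/C(C)=C/[C@@H](CO[Si](c1ccccc1)(c1ccccc1)C(C)(C)C)[C@@H](O)[C@H](C)[C@H](O[Si](C)(C)C(C)(C)C)[C@H](C)C/C(C)=C/CO)/C=C/[C@H]1OC(=O)C=C[C@@H]1C | intermediate
58 | 17-ketone 24-aldehyde: 16′-O-tert-butyldiphenylsilyl, 19-O-tert-butyldimethylsilyl (4S,5R,10S,16S,18R,19R,20R) | CC(=C/[C@@H](C)C/C=C/C(C)=C/[C@@H](CO[Si](c1ccccc1)(c1ccccc1)C(C)(C)C)C(=O)[C@H](C)[C@H](O[Si](C)(C)C(C)(C)C)[C@H](C)C/C(C)=C/C=O)/C=C/[C@H]1OC(=O)C=C[C@@H]1C | intermediate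
59 | C24 acid: 16′-O-tert-butyldiphenylsilyl, 19-O-tert-butyldimethylsilyl (4S,5R,10S,16S,18R,19R,20R) | CC(=C/[C@@H](C)C/C=C/C(C)=C/[C@@H](CO[Si](c1ccccc1)(c1ccccc1)C(C)(C)C)C(=O)[C@H](C)[C@H](O[Si](C)(C)C(C)(C)C)[C@H](C)C/C(C)=C/C(=O)O)/C=C/[C@H]1OC(=O)C=C[C@@H]1C | intermediate
60 | (2E,5R,6R,7R,9S,10E,12E,15S,16Z,18E)-6-hydroxy-9-(hydroxymethyl)-3,5,7,11,15,17-hexamethyl-19-[(2R,3S)-3-methyl-6-oxo-3,6-dihydro-2H-pyran-2-yl]-8-oxononadeca-2,10,12,16,18-pentaenoic acid | CC(=C/[C@@H](C)C/C=C/C(C)=C/[C@@H](CO)C(=O)[C@H](C)[C@H](O)[C@H](C)C/C(C)=C/C(=O)O)/C=C/[C@H]1OC(=O)C=C[C@@H]1C | target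

Total step count: 39.
Longest linear sequence: 24 steps (1 to 60 through steps 1–11, 13–15, 19–23 and 35–39).

Steps most likely to fail

Step 7. Regiocontrol may be lost through cobaltate attack at C19, or the Lewis acid may rearrange the epoxide to a ketone before carbonylation. The fallback sets out from aldehyde 3 and comes back at amide 13, building the same anti,anti triad by crotylation instead of carbonylation. Aldehyde 3 is treated with crotylborane 48 (made as in step 30; Si-face attack, anti addition against the Felkin preference) to give the homoallylic alcohol (2R,3S,4S)-1-[(tert-butyldimethylsilyl)oxy]-2,4-dimethylhex-5-en-3-ol F1. Silylation with tBuMe2SiOTf/2,6-lutidine gives the bis-silyl ether tert-butyl{[(2R,3S,4S)-3-[(tert-butyldimethylsilyl)oxy]-2,4-dimethylhex-5-en-1-yl]oxy}dimethylsilane F2. Oxidative cleavage of the vinyl group with RuCl3 (cat.)/NaIO4 gives (2R,3R,4R)-3,5-bis[(tert-butyldimethylsilyl)oxy]-2,4-dimethylpentanoic acid F3. Carbodiimide coupling of F3 with N,O-dimethylhydroxylamine gives 13.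

Step 35. Zinc insertion may be slow, the alkylpalladium intermediate may lose a β-hydride, or the dienyl iodide may isomerise, all at the expense of two advanced fragments. The fallback sets out from iodide 54 and vinyl iodide 33 and comes back at 56, moving the fragment union to a neutral sp2–sp2 Stille coupling at C13–C14; steps 22 and 23 are then not needed. Bis-stannane 34 is mono-iodinated with one equivalent of I2 to tributyl[(E)-2-iodoethenyl]stannane F4. The zinc reagent 55 from 54 is coupled with an excess of F4 (Pd(PPh3)4, THF) to give the vinylstannane (5S,6R)-6-[(1E,3Z,5S,7E)-3,5-dimethyl-8-(tributylstannyl)octa-1,3,7-trien-1-yl]-5-methyl-5,6-dihydro-2H-pyran-2-one F5. Stille coupling of F5 with 33 (PdCl2(MeCN)2, DMF) gives 56.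

Step 29. The formyl ylide may add sluggishly to the hindered α-branched (Z)-enal, the C8=C9 geometry may drift towards E at the temperature needed, or the product dienal may be homologated a second time. The fallback sets out from enal 43 and comes back at dienal 45, replacing the direct formyl olefination by an ester-level phosphonate olefination at room temperature followed by redox adjustment. Horner–Wadsworth–Emmons reaction of 43 with triethyl phosphonoacetate (LiCl, iPr2NEt, MeCN, rt) gives ethyl (2E,4Z,6R)-7-[(tert-butyldimethylsilyl)oxy]-4,6-dimethylhepta-2,4-dienoate F6. Reduction with iBu2AlH (CH2Cl2, −78 °C) gives (2E,4Z,6R)-7-[(tert-butyldimethylsilyl)oxy]-4,6-dimethylhepta-2,4-dien-1-ol F7. Oxidation of F7 with MnO2 (CH2Cl2, rt) gives 45.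

Further compounds
F1 | step 7 | (2R,3S,4S)-1-[(tert-butyldimethylsilyl)oxy]-2,4-dimethylhex-5-en-3-ol | C=C[C@H](C)[C@H](O)[C@H](C)CO[Si](C)(C)C(C)(C)C
F2 | step 7 | tert-butyl{[(2R,3S,4S)-3-[(tert-butyldimethylsilyl)oxy]-2,4-dimethylhex-5-en-1-yl]oxy}dimethylsilane | C=C[C@H](C)[C@H](O[Si](C)(C)C(C)(C)C)[C@H](C)CO[Si](C)(C)C(C)(C)C
F3 | step 7 | (2R,3R,4R)-3,5-bis[(tert-butyldimethylsilyl)oxy]-2,4-dimethylpentanoic acid | OC(=O)[C@H](C)[C@H](O[Si](C)(C)C(C)(C)C)[C@H](C)CO[Si](C)(C)C(C)(C)C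
F4 | step 35 | tributyl[(E)-2-iodoethenyl]stannane | CCCC[Sn](CCCC)(CCCC)/C=C/I
F5 | step 35 | (5S,6R)-6-[(1E,3Z,5S,7E)-3,5-dimethyl-8-(tributylstannyl)octa-1,3,7-trien-1-yl]-5-methyl-5,6-dihydro-2H-pyran-2-one | CC(=C/[C@@H](C)C/C=C/[Sn](CCCC)(CCCC)CCCC)/C=C/[C@H]1OC(=O)C=C[C@@H]1C
F6 | step 29 | ethyl (2E,4Z,6R)-7-[(tert-butyldimethylsilyl)oxy]-4,6-dimethylhepta-2,4-dienoate | CC(=C/[C@@H](C)CO[Si](C)(C)C(C)(C)C)/C=C/C(=O)OCC
F7 | step 29 | (2E,4Z,6R)-7-[(tert-butyldimethylsilyl)oxy]-4,6-dimethylhepta-2,4-dien-1-ol | CC(=C/[C@@H](C)CO[Si](C)(C)C(C)(C)C)/C=C/CO
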